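Both 2,3-dihydrobenzofurans (unit 1: benzo ring B and furan ring C, with guaiacyl ring A on C2; unit 2: furan ring D and benzo ring E, which carries the propenol chain) are disconnected at C2–C3. Each C2 is a methine bonded to O1 and to an aryl ring oxygenated para to it, and C3 lies 1,5 to it through C3a–C7a–O1, so a carbenoid at C3 can insert into an ArO–CH2–Ar C–H bond. One rhodium-catalysed operation on a linear three-ring bis(benzyl aryl ether) bearing two aryldiazoacetates closes rings C and D, forms both C2–C3 bonds and sets four stereocentres; methoxide then turns both esters trans.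

Key step: step 8

Assumption: the S-configured catalyst is taken to deliver the 2R configuration at both new C2 centres, in line with the sense of induction of this catalyst family in single-ring closures of the same kind; should a model ring closure show the opposite sense, the mirror-image catalyst Rh2(R-PTTL)4 is used and nothing else changes.

Remark: both units of the target are trans with 2R,3S configuration; at the ester stage the same spatial arrangement is named 2R,3R because the CIP ranking at C3 changes. Benzofuran numbering (O1, C2, C3, C3a, C4 to C7, C7a) is used for each unit.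

Step 1
Reactants: 1 vanillin
Product: 2 3-methoxy-4-(triisopropylsilyloxy)benzaldehyde
Conditions: TIPSCl, imidazole, DMF, rt
Reagents that add atoms: triisopropylsilyl chloride, CC(C)[Si](Cl)(C(C)C)C(C)C
Why: Imidazole-promoted O-silylation of a phenol is routine, and the bulky aryl TIPS ether is chosen because it withstands borohydride, Mitsunobu, palladium and brief cold methoxide while keeping ring A electron-rich for the later C–H insertion.

Step 2
Reactants: 2 3-methoxy-4-(triisopropylsilyloxy)benzaldehyde
Product: 3 [3-methoxy-4-(triisopropylsilyloxy)phenyl]methanol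
Conditions: NaBH4, MeOH, 0 °C
Reagents that add atoms: none
Why: Borohydride reduction of an aryl aldehyde to the benzylic alcohol is fast at 0 °C and leaves the aryl silyl ether alone.

Step 3
Reactants: 3 [3-methoxy-4-(triisopropylsilyloxy)phenyl]methanol; 4 5-iodovanillin
Product: 5 3-iodo-5-methoxy-4-{[3-methoxy-4-(triisopropylsilyloxy)phenyl]methoxy}benzaldehyde
Conditions: PPh3, DIAD, THF, 0 °C to rt
Reagents that add atoms: none
Why: Mitsunobu etherification joins the acidic phenol of 4 (para-formyl, ortho-iodo) to the primary benzylic alcohol under neutral conditions, which avoids an unstable para-silyloxybenzyl halide and keeps the silyl ether away from phenoxide in a dipolar solvent.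

Step 4
Reactants: 5 3-iodo-5-methoxy-4-{[3-methoxy-4-(triisopropylsilyloxy)phenyl]methoxy}benzaldehyde
Product: 6 (3-iodo-5-methoxy-4-{[3-methoxy-4-(triisopropylsilyloxy)phenyl]methoxy}phenyl)methanol
Conditions: NaBH4, THF/MeOH, 0 °C
Reagents that add atoms: none
Why: Chemoselective borohydride reduction of the aldehyde gives the ring B benzylic alcohol, the aryl iodide, the benzyl aryl ether and the silyl ether being inert.

Step 5
Reactants: 4 5-iodovanillin; 7 methyl (triphenylphosphoranylidene)acetate
Product: 8 methyl (E)-3-(4-hydroxy-3-iodo-5-methoxyphenyl)prop-2-enoate (methyl 5-iodoferulate)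
Conditions: 7 (1.5 equiv), toluene, 100 °C
Reagents that add atoms: none
Why: Wittig olefination with a stabilised ylide gives the E-cinnamate under thermodynamic control and tolerates the free phenol, and the iodine position is inherited from 4 so that no arene iodination with its regiochemical question is needed.

Step 6
Reactants: 6 (3-iodo-5-methoxy-4-{[3-methoxy-4-(triisopropylsilyloxy)phenyl]methoxy}phenyl)methanol; 8 methyl 5-iodoferulate
Product: 9 linear bis(aryl iodide), methyl (2E)-3-{3-iodo-4-[(3-iodo-5-methoxy-4-{[3-methoxy-4-(triisopropylsilyloxy)phenyl]methoxy}phenyl)methoxy]-5-methoxyphenyl}prop-2-enoate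
Conditions: PPh3, DIAD, THF, 0 °C to rt
Reagents that add atoms: none
Why: A second Mitsunobu etherification uses the phenol of 8, acidified by the para-acrylate and the ortho-iodine, as pronucleophile, so that no halide of the electron-rich ring B benzyl group is handled and the cinnamate, both iodides and the silyl ether stay spectators.

Step 7
Reactants: 9 linear bis(aryl iodide); 10 methyl diazoacetate
Product: 11 linear bis(aryldiazoacetate), methyl (2E)-3-{3-(1-diazo-2-methoxy-2-oxoethyl)-4-[(3-(1-diazo-2-methoxy-2-oxoethyl)-5-methoxy-4-{[3-methoxy-4-(triisopropylsilyloxy)phenyl]methoxy}phenyl)methoxy]-5-methoxyphenyl}prop-2-enoate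
Conditions: 10 (3 equiv), Pd(PPh3)4 (10 mol%), Ag2CO3 (1.0 equiv), Et3N (2.6 equiv), toluene, rt, dark
Reagents that add atoms: none
Why: Palladium-catalysed cross-coupling of aryl iodides with an acceptor diazo ester with retention of the diazo group (oxidative addition to zerovalent palladium, silver-assisted iodide abstraction, C-metalation of the deprotonated diazoacetate, reductive elimination) runs at room temperature, below the threshold for Heck reaction at the disubstituted cinnamate or for loss of N2, and installs both carbenoid precursors in one operation.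

Step 8
Reactants: 11 linear bis(aryldiazoacetate)
Product: 13 trans,trans triester, methyl (2R,3R)-7-methoxy-5-{(2R,3R)-7-methoxy-3-(methoxycarbonyl)-5-[(E)-3-methoxy-3-oxoprop-1-enyl]-2,3-dihydro-1-benzofuran-2-yl}-2-[3-methoxy-4-(triisopropylsilyloxy)phenyl]-2,3-dihydro-1-benzofuran-3-carboxylate, via bis-cis triester 12 (not isolated)
Conditions: Rh2(S-PTTL)4 (2 mol%; dirhodium tetrakis[N-phthaloyl-(S)-tert-leucinate]), toluene, −60 °C, slow addition of 11; then MeOH, NaOMe (0.3 equiv), 0 °C to rt; AcOH
Reagents that add atoms: none
Why: Each diazo ester loses N2 at a divalent rhodium centre of the paddlewheel complex to give an electrophilic donor/acceptor carbenoid, whose carbon takes up the neighbouring ArO–CH2–Ar C–H bond through a concerted, hydride-transfer-like three-centre transition state and so forms C2–C3. The closest known reaction is the dirhodium-carboxylate-catalysed enantioselective intramolecular C–H insertion of ortho-benzyloxy aryldiazoacetates to cis-2-aryl-2,3-dihydrobenzofuran-3-carboxylates followed by base epimerisation to trans, applied here at two independent sites of one molecule. Ring C and ring D each close by 1,5 C–H insertion, a five-membered closure in which the carbenoid carbon becomes C3 and the benzylic ether carbon becomes C2. C2 of each unit is set by the chiral phthalimido-tert-leucinate ligand sphere, which picks one of the two benzylic hydrogens (catalyst control, expected 2R twice), while C3 is first set cis by the compact insertion transition state and then turned trans under thermodynamic control when methoxide reversibly forms the ester enolate; C2 has no acidic hydrogen and is not touched. The step needs site selectivity, which is secured because each carbenoid has a single doubly activated C–H bond (alpha to oxygen, benzylic to a para-oxygenated ring) within five-ring reach, the methoxy groups lying on the far side of each ether oxygen, and chemoselectivity, which is secured because the only alkene is a remote electron-poor cinnamate. Since the two catalyst-controlled events are independent, a wrong-sense insertion at one site should appear mainly as a separable diastereomer and not as the enantiomer.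

Step 9
Reactants: 13 trans,trans triester
Product: 14 triol silyl ether, [(2R,3S)-5-{(2R,3S)-3-(hydroxymethyl)-5-[(E)-3-hydroxyprop-1-enyl]-7-methoxy-2,3-dihydro-1-benzofuran-2-yl}-7-methoxy-2-[3-methoxy-4-(triisopropylsilyloxy)phenyl]-2,3-dihydro-1-benzofuran-3-yl]methanol
Conditions: iBu2AlH (7 equiv), CH2Cl2, −78 to −20 °C; aq potassium sodium tartrate
Reagents that add atoms: none
Why: iBu2AlH reduces the two saturated esters and, by 1,2-addition, the enoate to primary alcohols at low temperature without base, so that the trans C2/C3 centres and the E-alkene are retained and the aryl silyl ether and benzylic aryl ethers are untouched.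

Step 10
Reactants: 14 triol silyl ether
Product: 15 target, 4-[(2R,3S)-3-(hydroxymethyl)-5-{(2R,3S)-3-(hydroxymethyl)-5-[(E)-3-hydroxyprop-1-enyl]-7-methoxy-2,3-dihydro-1-benzofuran-2-yl}-7-methoxy-2,3-dihydro-1-benzofuran-2-yl]-2-methoxyphenol
Conditions: Bu4NF, AcOH (1:1), THF, 0 °C
Reagents that add atoms: none
Why: Fluoride cleaves the aryl Si–O bond selectively, and acetic acid buffering protonates the phenoxide at once so that it cannot expel O1 of ring C through a quinone methide, which leaves all four stereocentres intact.

Compound list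
1 | vanillin (4-hydroxy-3-methoxybenzaldehyde) | COc1cc(C=O)ccc1O | starting material
2 | 3-methoxy-4-(triisopropylsilyloxy)benzaldehyde | COc1cc(C=O)ccc1O[Si](C(C)C)(C(C)C)C(C)C | intermediate
3 | [3-methoxy-4-(triisopropylsilyloxy)phenyl]methanol | COc1cc(CO)ccc1O[Si](C(C)C)(C(C)C)C(C)C | intermediate
4 | 5-iodovanillin (4-hydroxy-3-iodo-5-methoxybenzaldehyde) | COc1cc(C=O)cc(I)c1O | starting material
5 | 3-iodo-5-methoxy-4-{[3-methoxy-4-(triisopropylsilyloxy)phenyl]methoxy}benzaldehyde | COc1cc(C=O)cc(I)c1OCc1ccc(O[Si](C(C)C)(C(C)C)C(C)C)c(OC)c1 | intermediate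
6 | (3-iodo-5-methoxy-4-{[3-methoxy-4-(triisopropylsilyloxy)phenyl]methoxy}phenyl)methanol | COc1cc(CO)cc(I)c1OCc1ccc(O[Si](C(C)C)(C(C)C)C(C)C)c(OC)c1 | intermediate
7 | methyl (triphenylphosphoranylidene)acetate | COC(=O)C=P(c1ccccc1)(c1ccccc1)c1ccccc1 | starting material
8 | methyl (E)-3-(4-hydroxy-3-iodo-5-methoxyphenyl)prop-2-enoate (methyl 5-iodoferulate) | COC(=O)/C=C/c1cc(OC)c(O)c(I)c1 | intermediate
9 | linear bis(aryl iodide): ring E iodoferulate O-benzylated by ring B, ring B iodide O-benzylated by silylated ring A | COC(=O)/C=C/c1cc(OC)c(OCc2cc(OC)c(OCc3ccc(O[Si](C(C)C)(C(C)C)C(C)C)c(OC)c3)c(I)c2)c(I)c1 | intermediate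
10 | methyl diazoacetate | COC(=O)C=[N+]=[N-] | starting material
11 | linear bis(aryldiazoacetate): as 9 with each iodine replaced by C(=N2)CO2Me | COC(=O)/C=C/c1cc(OC)c(OCc2cc(OC)c(OCc3ccc(O[Si](C(C)C)(C(C)C)C(C)C)c(OC)c3)c(C(=[N+]=[N-])C(=O)OC)c2)c(C(=[N+]=[N-])C(=O)OC)c1 | intermediate
12 | bis-cis triester, (2R,3S) in unit 1 and (2R,3S) in unit 2, ring A silyl ether | COc1cc([C@@H]2Oc3c(OC)cc([C@@H]4Oc5c(OC)cc(/C=C/C(=O)OC)cc5[C@@H]4C(=O)OC)cc3[C@@H]2C(=O)OC)ccc1O[Si](C(C)C)(C(C)C)C(C)C | intermediate
13 | trans,trans triester, (2R,3R) in unit 1 and (2R,3R) in unit 2, ring A silyl ether | COc1cc([C@@H]2Oc3c(OC)cc([C@@H]4Oc5c(OC)cc(/C=C/C(=O)OC)cc5[C@H]4C(=O)OC)cc3[C@H]2C(=O)OC)ccc1O[Si](C(C)C)(C(C)C)C(C)C | intermediate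
14 | triol silyl ether, (2R,3S) in both units, E-allylic alcohol | COc1cc([C@@H]2Oc3c(OC)cc([C@@H]4Oc5c(OC)cc(/C=C/CO)cc5[C@H]4CO)cc3[C@H]2CO)ccc1O[Si](C(C)C)(C(C)C)C(C)C | intermediate
15 | CNP0250921.1, 4-[(2R,3S)-3-(hydroxymethyl)-5-{(2R,3S)-3-(hydroxymethyl)-5-[(E)-3-hydroxyprop-1-enyl]-7-methoxy-2,3-dihydro-1-benzofuran-2-yl}-7-methoxy-2,3-dihydro-1-benzofuran-2-yl]-2-methoxyphenol | COc1cc([C@@H]2Oc3c(OC)cc([C@@H]4Oc5c(OC)cc(/C=C/CO)cc5[C@H]4CO)cc3[C@H]2CO)ccc1O | target

Total steps: 10. Longest linear sequence: 9 steps (steps 1, 2, 3, 4, 6, 7, 8, 9 and 10, from vanillin).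

Steps most likely to fail

Step 8. The two carbene centres may interfere with each other: carbene–diazo coupling between molecules would give azines, alkenes and oligomers, and one site may insert with lower selectivity once the other has reacted. Methoxide may also open a furan ring by β-elimination of the O1 phenoxide instead of only epimerising C3, or may start to remove the silyl group. The fallback splits the twofold event into two single ring closures of the established kind, each purified. Setting out from alcohol 6, acetylation (Ac2O, pyridine) would give the benzylic acetate F1. Coupling with 10 under the conditions of step 7 would give the mono(aryldiazoacetate) F2. Insertion with Rh2(S-PTTL)4 in toluene at −60 °C would give the cis ester acetate F3, which is not isolated. NaOMe in MeOH in the same flask would epimerise C3 and remove the acetate by transesterification, giving the trans ester alcohol F4 with unit 1 complete. Mitsunobu coupling with 8 would give the aryl iodide F5, and a second palladium coupling with 10 the diazo ester F6. A second insertion would give the unit-2-cis triester F7, again not isolated, and methoxide equilibration returns the route at 13.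

Step 7. Oxidative addition or C-metalation at the two ortho-alkoxy-flanked iodides may stall after one coupling, or the product may lose N2 at palladium and decompose through a carbene, so that mono-coupled and reduced material accumulates. The fallback builds the diazo groups in two known operations. Setting out from 9, twofold Negishi-type coupling with the Reformatsky reagent BrZnCH2CO2Me (Pd2(dba)3, XPhos, THF, 50 °C) would give the bis(methyl arylacetate) F8. Regitz diazo transfer (p-ABSA, DBU, MeCN, 0 °C to rt) would then convert both activated methylene groups into diazo groups and return the route at 11.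

Step 6. The Mitsunobu betaine may fail to engage the doubly ortho-substituted phenol 8, so that the activated alcohol is consumed by N-alkylation of the hydrazide or by self-etherification. The fallback changes the bond-forming mode to an SN2 alkylation. Setting out from 6, Appel bromination (CBr4, PPh3, CH2Cl2, 0 °C) would give the benzylic bromide F9, which is used at once in a Williamson etherification of 8 (K2CO3, acetone, 50 °C) and returns the route at 9.

Further compounds
F1 | step 8 | (3-iodo-5-methoxy-4-{[3-methoxy-4-(triisopropylsilyloxy)phenyl]methoxy}phenyl)methyl acetate | CC(=O)OCc1cc(OC)c(OCc2ccc(O[Si](C(C)C)(C(C)C)C(C)C)c(OC)c2)c(I)c1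
F2 | step 8 | methyl 2-[5-(acetoxymethyl)-3-methoxy-2-{[3-methoxy-4-(triisopropylsilyloxy)phenyl]methoxy}phenyl]-2-diazoacetate | CC(=O)OCc1cc(OC)c(OCc2ccc(O[Si](C(C)C)(C(C)C)C(C)C)c(OC)c2)c(C(=[N+]=[N-])C(=O)OC)c1
F3 | step 8 | methyl (2R,3S)-5-(acetoxymethyl)-7-methoxy-2-[3-methoxy-4-(triisopropylsilyloxy)phenyl]-2,3-dihydro-1-benzofuran-3-carboxylate (cis, not isolated) | COc1cc([C@@H]2Oc3c(OC)cc(COC(C)=O)cc3[C@@H]2C(=O)OC)ccc1O[Si](C(C)C)(C(C)C)C(C)C
F4 | step 8 | methyl (2R,3R)-5-(hydroxymethyl)-7-methoxy-2-[3-methoxy-4-(triisopropylsilyloxy)phenyl]-2,3-dihydro-1-benzofuran-3-carboxylate (trans) | COc1cc([C@@H]2Oc3c(OC)cc(CO)cc3[C@H]2C(=O)OC)ccc1O[Si](C(C)C)(C(C)C)C(C)C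
F5 | step 8 | methyl (2R,3R)-5-({2-iodo-6-methoxy-4-[(E)-3-methoxy-3-oxoprop-1-enyl]phenoxy}methyl)-7-methoxy-2-[3-methoxy-4-(triisopropylsilyloxy)phenyl]-2,3-dihydro-1-benzofuran-3-carboxylate | COc1cc([C@@H]2Oc3c(OC)cc(COc4c(OC)cc(/C=C/C(=O)OC)cc4I)cc3[C@H]2C(=O)OC)ccc1O[Si](C(C)C)(C(C)C)C(C)C
F6 | step 8 | methyl (2R,3R)-5-({2-(1-diazo-2-methoxy-2-oxoethyl)-6-methoxy-4-[(E)-3-methoxy-3-oxoprop-1-enyl]phenoxy}methyl)-7-methoxy-2-[3-methoxy-4-(triisopropylsilyloxy)phenyl]-2,3-dihydro-1-benzofuran-3-carboxylate | COc1cc([C@@H]2Oc3c(OC)cc(COc4c(OC)cc(/C=C/C(=O)OC)cc4C(=[N+]=[N-])C(=O)OC)cc3[C@H]2C(=O)OC)ccc1O[Si](C(C)C)(C(C)C)C(C)C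
F7 | step 8 | triester with unit 1 trans (2R,3R) and unit 2 cis (2R,3S), ring A silyl ether (not isolated) | COc1cc([C@@H]2Oc3c(OC)cc([C@@H]4Oc5c(OC)cc(/C=C/C(=O)OC)cc5[C@@H]4C(=O)OC)cc3[C@H]2C(=O)OC)ccc1O[Si](C(C)C)(C(C)C)C(C)C
F8 | step 7 | linear bis(methyl arylacetate): as 9 with each iodine replaced by CH2CO2Me | COC(=O)/C=C/c1cc(OC)c(OCc2cc(OC)c(OCc3ccc(O[Si](C(C)C)(C(C)C)C(C)C)c(OC)c3)c(CC(=O)OC)c2)c(CC(=O)OC)c1
F9 | step 6 | 5-(bromomethyl)-1-iodo-3-methoxy-2-{[3-methoxy-4-(triisopropylsilyloxy)phenyl]methoxy}benzene | COc1cc(CBr)cc(I)c1OCc1ccc(O[Si](C(C)C)(C(C)C)C(C)C)c(OC)c1
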